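The (2S)-flavanone is cut last across ring C at C3–C4 and O1–C2. Ring A arrives as salicylaldehyde 17 (C4 as the formyl carbon, O1 as the free phenol). Ring B arrives as aryl-propiolate 9, which carries C2 and C3 as an alkyne and, on C3, a tert-butoxycarbonyl group that is not in the target.
The key step is a rhodium-catalysed hydroacylation of the alkyne (C3–C4), relayed in the same flask to a cinchona-thiourea-catalysed oxa-Michael closure (O1–C2, sets C2). The enabling feature is the O1–H hydroxyl on C8a of ring A, ortho to the C4 formyl group: it anchors rhodium for insertion into the formyl C–H bond and then closes ring C. The temporary C3 ester polarises the alkyne, activates C2 and gives the thiourea its binding site.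
Rings A and B are bought as benzene rings (phloroglucinol, 2,4-dihydroxybenzaldehyde); ring C is the only ring formed, in step 12.
Both side chains come from aromatic Claisen shifts: the 8-prenyl group from the 1,1-dimethylallyl ether of the oxygen that becomes O1, and the 5'-(1,1-dimethylallyl) group from the 4'-O-prenyl ether.
One acidic end step removes the four MOM ethers and the C3 ester (decarboxylation).

Key step: step 12

Assumption: the thiourea built on 9-amino-9-deoxy-epi-quinidine is taken to give the 2S series in step 12; should a first run show the opposite sense, its quinine-derived pseudoenantiomer is used with nothing else changed.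

Step 1
Reactants: 1 2,4-dihydroxybenzaldehyde
Product: 2 2-hydroxy-4-[(3-methylbut-2-en-1-yl)oxy]benzaldehyde
Conditions: prenyl bromide (1.05 equiv), K2CO3, acetone, rt
Reagents that add atoms: prenyl bromide (1-bromo-3-methylbut-2-ene), CC(C)=CCBr
Why: Williamson etherification, selective for O4 because the 2-OH is hydrogen-bonded to the formyl oxygen and much less nucleophilic.

Step 2
Reactants: 2 2-hydroxy-4-[(3-methylbut-2-en-1-yl)oxy]benzaldehyde
Product: 3 2-(methoxymethoxy)-4-[(3-methylbut-2-en-1-yl)oxy]benzaldehyde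
Conditions: NaH, MOMCl, DMF, 0 °C to rt
Reagents that add atoms: chloromethyl methyl ether (MOMCl), COCCl
Why: Williamson-type MOM protection of the sodium phenoxide, which also removes the chelate whose bond fixation would steer the coming Claisen shift to C3.

Step 3
Reactants: 3 2-(methoxymethoxy)-4-[(3-methylbut-2-en-1-yl)oxy]benzaldehyde
Product: 5 4-hydroxy-2-(methoxymethoxy)-5-(2-methylbut-3-en-2-yl)benzaldehyde, via ortho-dienone 4 (not isolated)
Conditions: N,N-diethylaniline, 190 °C, Ar
Reagents that add atoms: none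
Why: aromatic Claisen rearrangement followed by tautomerisation of dienone 4; the prenyl ether necessarily delivers the inverted 1,1-dimethylallyl group, and C5 should be preferred over C3, which lies between two oxygen substituents and would have to carry the new quaternary carbon.

Step 4
Reactants: 5 4-hydroxy-2-(methoxymethoxy)-5-(2-methylbut-3-en-2-yl)benzaldehyde
Product: 6 2,4-bis(methoxymethoxy)-5-(2-methylbut-3-en-2-yl)benzaldehyde
Conditions: NaH, MOMCl, DMF, 0 °C to rt
Reagents that add atoms: chloromethyl methyl ether (MOMCl), COCCl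
Why: Williamson-type MOM protection; the small electrophile should reach the phenoxide next to the quaternary carbon.

Step 5
Reactants: 6 2,4-bis(methoxymethoxy)-5-(2-methylbut-3-en-2-yl)benzaldehyde
Product: 7 1-ethynyl-2,4-bis(methoxymethoxy)-5-(2-methylbut-3-en-2-yl)benzene
Conditions: dimethyl (1-diazo-2-oxopropyl)phosphonate, K2CO3, MeOH, 0 °C to rt
Reagents that add atoms: dimethyl (1-diazo-2-oxopropyl)phosphonate (Bestmann–Ohira reagent), COP(=O)(OC)C(=[N+]=[N-])C(C)=O
Why: Seyferth–Gilbert homologation in the Ohira–Bestmann variant, whose carbonate/methanol conditions leave the MOM ethers and the alkene untouched.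

Step 6
Reactants: 7 1-ethynyl-2,4-bis(methoxymethoxy)-5-(2-methylbut-3-en-2-yl)benzene
Product: 9 tert-butyl 3-[2,4-bis(methoxymethoxy)-5-(2-methylbut-3-en-2-yl)phenyl]prop-2-ynoate, via lithium acetylide 8 (not isolated)
Conditions: n-BuLi, THF, −78 °C; then Boc2O, −78 °C to 0 °C; H2O
Reagents that add atoms: di-tert-butyl dicarbonate (Boc2O), CC(C)(C)OC(=O)OC(=O)OC(C)(C)C
Why: deprotonation of the terminal alkyne and acylation of the lithium acetylide by Boc2O, a standard route to tert-butyl alkynoates; at −78 °C the alkyne C–H should be removed well before any ortho-lithiation next to the MOM groups.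

Step 7
Reactants: 10 phloroglucinol
Product: 11 3,5-bis(methoxymethoxy)phenol
Conditions: MOMCl (2.0 equiv), i-Pr2NEt, CH2Cl2/DMF, 0 °C to rt
Reagents that add atoms: chloromethyl methyl ether (MOMCl), COCCl
Why: statistical Williamson-type MOM protection of a threefold symmetric triol, with the bis-ether separated from mono- and tris-ether by chromatography.

Step 8
Reactants: 11 3,5-bis(methoxymethoxy)phenol
Product: 12 1,3-bis(methoxymethoxy)-5-[(2-methylbut-3-yn-2-yl)oxy]benzene
Conditions: 3-chloro-3-methylbut-1-yne, CuCl2·2H2O (cat.), DBU, MeCN, 0 °C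
Reagents that add atoms: 3-chloro-3-methylbut-1-yne, C#CC(C)(C)Cl
Why: copper-catalysed propargylic etherification of a phenol with a tertiary propargylic chloride, the standard entry to aryl 1,1-dimethylpropargyl ethers.

Step 9
Reactants: 12 1,3-bis(methoxymethoxy)-5-[(2-methylbut-3-yn-2-yl)oxy]benzene
Product: 13 1,3-bis(methoxymethoxy)-5-[(2-methylbut-3-en-2-yl)oxy]benzene
Conditions: H2 (1 atm), Pd on CaCO3 poisoned with Pb(OAc)2 (Lindlar catalyst), quinoline, EtOAc, 0 °C
Reagents that add atoms: none
Why: Lindlar semi-hydrogenation stops at the alkene, and the low temperature keeps the product ether from rearranging early.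

Step 10
Reactants: 13 1,3-bis(methoxymethoxy)-5-[(2-methylbut-3-en-2-yl)oxy]benzene
Product: 15 3,5-bis(methoxymethoxy)-2-(3-methylbut-2-en-1-yl)phenol, via ortho-dienone 14 (not isolated)
Conditions: toluene, 110 °C
Reagents that add atoms: none
Why: aromatic Claisen rearrangement of the aryl 1,1-dimethylallyl ether, which now delivers the normal prenyl group to one of two equivalent ortho carbons and so places it next to the oxygen that becomes O1, followed by tautomerisation of dienone 14.

Step 11
Reactants: 15 3,5-bis(methoxymethoxy)-2-(3-methylbut-2-en-1-yl)phenol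
Product: 17 2-hydroxy-4,6-bis(methoxymethoxy)-3-(3-methylbut-2-en-1-yl)benzaldehyde, via salicyl alcohol 16 (not isolated)
Conditions: MgCl2, Et3N, paraformaldehyde, MeCN, reflux; aq. NH4Cl
Reagents that add atoms: paraformaldehyde (formaldehyde), C=O
Why: magnesium-phenoxide-directed ortho-formylation (Casnati–Skattebøl conditions), in which the only free ortho carbon is hydroxymethylated and alcohol 16 is oxidised by a second formaldehyde through Oppenauer-type hydride transfer, so the formyl group can only enter next to the free hydroxyl.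

Step 12
Reactants: 17 2-hydroxy-4,6-bis(methoxymethoxy)-3-(3-methylbut-2-en-1-yl)benzaldehyde; 9 tert-butyl 3-[2,4-bis(methoxymethoxy)-5-(2-methylbut-3-en-2-yl)phenyl]prop-2-ynoate
Product: 19 tert-butyl (2S,3R)-2-[2,4-bis(methoxymethoxy)-5-(2-methylbut-3-en-2-yl)phenyl]-5,7-bis(methoxymethoxy)-8-(3-methylbut-2-en-1-yl)-4-oxo-3,4-dihydro-2H-chromene-3-carboxylate (in equilibrium with its enol), via alkylidene β-keto ester 18 (not isolated)
Conditions: [Rh(cod)OMe]2 (2.5 mol %), 1,1'-bis(diphenylphosphino)ferrocene (5 mol %), toluene, 60 °C; then −25 °C, 1-[3,5-bis(trifluoromethyl)phenyl]-3-[(9R)-6'-methoxycinchonan-9-yl]thiourea (10 mol %)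
Reagents that add atoms: none
Why: Proposed new method: monovalent rhodium, anchored by the phenoxide O1 of 17, should insert into the formyl C4–H bond, the alkyne of 9 should insert into the Rh–H bond with the hydride going to the aryl-bearing carbon, and reductive elimination should form C3–C4 to give alkylidene β-keto ester 18, which the bifunctional thiourea then closes by oxa-Michael addition of O1 to C2. The closest known reaction types are the rhodium-catalysed hydroacylation of alkynes with salicylaldehydes (also in tandem with base-promoted oxa-Michael closure to racemic chroman-4-ones) and the cinchona-thiourea-catalysed enantioselective cyclisation of tert-butyl 2-(2-hydroxybenzoyl)-3-arylacrylates; new are the aryl-propiolate as the alkyne partner and the relay of the two catalysts in one flask. Ring C is the only ring formed and closes in the 6-endo-trig mode. C2 is set by the catalyst, whose thiourea binds the two carbonyl groups of the β-keto ester while its quinuclidine nitrogen activates O1–H so that O1 reaches one face of C2; C3 is epimerisable (trans by equilibration) and is erased in step 13. The step needs regioselective insertion (secured by the polarisation of the ynoate, hydride to the β-carbon, in line with 1-aryl-1-alkynes where the acyl group goes to the carbon remote from the aryl group), chemoselectivity for the alkyne over the three alkenes and for O1 over the other ring A oxygens (O5 and O7 are MOM ethers, so only the 8-prenyl isomer can form), and no ring closure before the chiral catalyst is added (no base is present and 18 is a neutral, hydrogen-bonded phenol).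

Step 13
Reactants: 19 tert-butyl (2S,3R)-2-[2,4-bis(methoxymethoxy)-5-(2-methylbut-3-en-2-yl)phenyl]-5,7-bis(methoxymethoxy)-8-(3-methylbut-2-en-1-yl)-4-oxo-3,4-dihydro-2H-chromene-3-carboxylate (used crude)
Product: 21 AChE-IN-17, (2S)-2-[2,4-dihydroxy-5-(2-methylbut-3-en-2-yl)phenyl]-5,7-dihydroxy-8-(3-methylbut-2-en-1-yl)-2,3-dihydro-4H-chromen-4-one, via β-keto acid 20 (not isolated)
Conditions: 3 M aq. HCl/MeOH (1:4), 45 °C
Reagents that add atoms: none
Why: acid-catalysed acetal exchange removes the four MOM groups and AAL1 cleavage of the tert-butyl ester gives β-keto acid 20, which loses CO2 through the usual cyclic transition state (ketonic cleavage of a β-keto ester); C2 should survive because its epimerisation by retro-oxa-Michael opening needs base, and methanolic HCl of this strength is the usual reagent for MOM removal from prenylated flavanones.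

Compound list
1 | 2,4-dihydroxybenzaldehyde | O=Cc1ccc(O)cc1O | starting material
2 | 2-hydroxy-4-[(3-methylbut-2-en-1-yl)oxy]benzaldehyde | O=Cc1ccc(OCC=C(C)C)cc1O | intermediate
3 | 2-(methoxymethoxy)-4-[(3-methylbut-2-en-1-yl)oxy]benzaldehyde | O=Cc1ccc(OCC=C(C)C)cc1OCOC | intermediate
4 | 2-(methoxymethoxy)-5-(2-methylbut-3-en-2-yl)-4-oxocyclohexa-2,6-diene-1-carbaldehyde (ortho-dienone, racemic) | O=CC1=CC(C(C)(C)C=C)C(=O)C=C1OCOC | intermediate (not isolated)
5 | 4-hydroxy-2-(methoxymethoxy)-5-(2-methylbut-3-en-2-yl)benzaldehyde | O=Cc1cc(C(C)(C)C=C)c(O)cc1OCOC | intermediate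
6 | 2,4-bis(methoxymethoxy)-5-(2-methylbut-3-en-2-yl)benzaldehyde | O=Cc1cc(C(C)(C)C=C)c(OCOC)cc1OCOC | intermediate
7 | 1-ethynyl-2,4-bis(methoxymethoxy)-5-(2-methylbut-3-en-2-yl)benzene | C#Cc1cc(C(C)(C)C=C)c(OCOC)cc1OCOC | intermediate
8 | lithium acetylide of 7 | [Li]C#Cc1cc(C(C)(C)C=C)c(OCOC)cc1OCOC | intermediate (not isolated)
9 | tert-butyl 3-[2,4-bis(methoxymethoxy)-5-(2-methylbut-3-en-2-yl)phenyl]prop-2-ynoate | CC(C)(C)OC(=O)C#Cc1cc(C(C)(C)C=C)c(OCOC)cc1OCOC | intermediate
10 | phloroglucinol (benzene-1,3,5-triol) | Oc1cc(O)cc(O)c1 | starting material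
11 | 3,5-bis(methoxymethoxy)phenol | Oc1cc(OCOC)cc(OCOC)c1 | intermediate
12 | 1,3-bis(methoxymethoxy)-5-[(2-methylbut-3-yn-2-yl)oxy]benzene | C#CC(C)(C)Oc1cc(OCOC)cc(OCOC)c1 | intermediate
13 | 1,3-bis(methoxymethoxy)-5-[(2-methylbut-3-en-2-yl)oxy]benzene | C=CC(C)(C)Oc1cc(OCOC)cc(OCOC)c1 | intermediate
14 | 3,5-bis(methoxymethoxy)-6-(3-methylbut-2-en-1-yl)cyclohexa-2,4-dien-1-one (ortho-dienone, racemic) | CC(C)=CCC1C(=O)C=C(OCOC)C=C1OCOC | intermediate (not isolated)
15 | 3,5-bis(methoxymethoxy)-2-(3-methylbut-2-en-1-yl)phenol | CC(C)=CCc1c(O)cc(OCOC)cc1OCOC | intermediate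
16 | 2-(hydroxymethyl)-3,5-bis(methoxymethoxy)-6-(3-methylbut-2-en-1-yl)phenol (as its magnesium phenoxide) | OCc1c(O)c(CC=C(C)C)c(OCOC)cc1OCOC | intermediate (not isolated)
17 | 2-hydroxy-4,6-bis(methoxymethoxy)-3-(3-methylbut-2-en-1-yl)benzaldehyde | O=Cc1c(O)c(CC=C(C)C)c(OCOC)cc1OCOC | intermediate
18 | tert-butyl (2Z)-2-[2-hydroxy-4,6-bis(methoxymethoxy)-3-(3-methylbut-2-en-1-yl)benzoyl]-3-[2,4-bis(methoxymethoxy)-5-(2-methylbut-3-en-2-yl)phenyl]prop-2-enoate | CC(C)(C)OC(=O)/C(=C\c1cc(C(C)(C)C=C)c(OCOC)cc1OCOC)C(=O)c1c(O)c(CC=C(C)C)c(OCOC)cc1OCOC | intermediate (not isolated)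
19 | tert-butyl (2S,3R)-2-[2,4-bis(methoxymethoxy)-5-(2-methylbut-3-en-2-yl)phenyl]-5,7-bis(methoxymethoxy)-8-(3-methylbut-2-en-1-yl)-4-oxo-3,4-dihydro-2H-chromene-3-carboxylate (trans keto form drawn) | C=CC(C)(C)c1cc([C@@H]2[C@@H](C(=O)OC(C)(C)C)C(=O)c3c(OCOC)cc(OCOC)c(CC=C(C)C)c3O2)c(OCOC)cc1OCOC | intermediate
20 | (2S,3R)-2-[2,4-dihydroxy-5-(2-methylbut-3-en-2-yl)phenyl]-5,7-dihydroxy-8-(3-methylbut-2-en-1-yl)-4-oxo-3,4-dihydro-2H-chromene-3-carboxylic acid (drawn with all MOM groups already gone; the order of the cleavages is immaterial) | C=CC(C)(C)c1cc([C@@H]2[C@@H](C(=O)O)C(=O)c3c(O)cc(O)c(CC=C(C)C)c3O2)c(O)cc1O | intermediate (not isolated)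
21 | AChE-IN-17, (2S)-2-[2,4-dihydroxy-5-(2-methylbut-3-en-2-yl)phenyl]-5,7-dihydroxy-8-(3-methylbut-2-en-1-yl)-2,3-dihydro-4H-chromen-4-one | C=CC(C)(C)c1cc([C@@H]2CC(=O)c3c(O)cc(O)c(CC=C(C)C)c3O2)c(O)cc1O | target

Total step count: 13
Longest linear sequence: 8 steps (steps 1 to 6, then 12 and 13)

Steps most likely to fail

Step 12 (bears the label "Proposed new method:"). What may go wrong: hydride insertion in the wrong sense, conjugate addition of the phenol to the ynoate instead of C–H insertion, or ring closure during the rhodium stage before the chiral catalyst is present, which would erode the enantiomeric purity.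

Step 3. What may go wrong: poor selectivity between migration to C5 and to C3, and thermal loss of the prenyl group at 190 °C. The fallback avoids the sigmatropic shift and sets out from 1. Bromination (Br2, AcOH, rt) should give 5-bromo-2,4-dihydroxybenzaldehyde F1, and double MOM protection (NaH, MOMCl, DMF) should give 5-bromo-2,4-bis(methoxymethoxy)benzaldehyde F2. A γ-selective Suzuki–Miyaura coupling of F2 with prenylboronic acid pinacol ester (Pd(OAc)2, a biarylphosphine ligand chosen for the branched product, K3PO4, THF/H2O) should install the 1,1-dimethylallyl group directly and come back at 6.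

Step 13. What may go wrong: slow ester cleavage that forces long acid exposure, with hydration of the prenyl group or its cyclisation onto O7, and acid-promoted ionisation of the C2–O1 bond next to the electron-rich ring B. The fallback changes the temporary ester so that it leaves without acid and sets out from 8. Trapping 8 with allyl chloroformate instead of Boc2O should give prop-2-en-1-yl 3-[2,4-bis(methoxymethoxy)-5-(2-methylbut-3-en-2-yl)phenyl]prop-2-ynoate F3. Under the conditions of step 12 with 17, F3 should pass through the allyl alkylidene β-keto ester F4 (not isolated) to the allyl ester analogue of 19, F5. Zerovalent palladium (Pd(PPh3)4, HCO2H/Et3N with the acid in excess, THF, rt) should remove the allyl group and the carboxyl group under neutral to weakly acidic conditions to give (2S)-2-[2,4-bis(methoxymethoxy)-5-(2-methylbut-3-en-2-yl)phenyl]-5,7-bis(methoxymethoxy)-8-(3-methylbut-2-en-1-yl)-2,3-dihydro-4H-chromen-4-one F6. A short treatment of F6 with methanolic HCl at room temperature, which now only has to cleave MOM ethers, comes back at 21.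

Further compounds
F1 | step 3 | 5-bromo-2,4-dihydroxybenzaldehyde | O=Cc1cc(Br)c(O)cc1O
F2 | step 3 | 5-bromo-2,4-bis(methoxymethoxy)benzaldehyde | O=Cc1cc(Br)c(OCOC)cc1OCOC
F3 | step 13 | prop-2-en-1-yl 3-[2,4-bis(methoxymethoxy)-5-(2-methylbut-3-en-2-yl)phenyl]prop-2-ynoate | C=CCOC(=O)C#Cc1cc(C(C)(C)C=C)c(OCOC)cc1OCOC
F4 | step 13 | prop-2-en-1-yl (2Z)-2-[2-hydroxy-4,6-bis(methoxymethoxy)-3-(3-methylbut-2-en-1-yl)benzoyl]-3-[2,4-bis(methoxymethoxy)-5-(2-methylbut-3-en-2-yl)phenyl]prop-2-enoate | C=CCOC(=O)/C(=C\c1cc(C(C)(C)C=C)c(OCOC)cc1OCOC)C(=O)c1c(O)c(CC=C(C)C)c(OCOC)cc1OCOC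
F5 | step 13 | prop-2-en-1-yl (2S,3R)-2-[2,4-bis(methoxymethoxy)-5-(2-methylbut-3-en-2-yl)phenyl]-5,7-bis(methoxymethoxy)-8-(3-methylbut-2-en-1-yl)-4-oxo-3,4-dihydro-2H-chromene-3-carboxylate | C=CC(C)(C)c1cc([C@@H]2[C@@H](C(=O)OCC=C)C(=O)c3c(OCOC)cc(OCOC)c(CC=C(C)C)c3O2)c(OCOC)cc1OCOC
F6 | step 13 | (2S)-2-[2,4-bis(methoxymethoxy)-5-(2-methylbut-3-en-2-yl)phenyl]-5,7-bis(methoxymethoxy)-8-(3-methylbut-2-en-1-yl)-2,3-dihydro-4H-chromen-4-one | C=CC(C)(C)c1cc([C@@H]2CC(=O)c3c(OCOC)cc(OCOC)c(CC=C(C)C)c3O2)c(OCOC)cc1OCOC
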